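**Plan**
The target, (1R,2R,5S,6S)-2,6-bis(3,4-dimethoxyphenyl)-3,7-dioxabicyclo[3.3.0]octan-1-ol, is cut at C1–OH/C5–H (syn hydration of a C1=C5 alkene), at O3–C4 (O3 goes back to C1 as an oxirane O3–C2–C1), at C1–C5 (Heck) and at C6–O7 (allylic etherification), which leads to two cinnamyl C3 units.
Enabling feature: in the oxolane ring C1(OH)–C2(H)Ar–O3–C4H2–C5(H), O3 sits 1,3 to C5 across C1. The ring is therefore the hydrate of a 2-aryl-2,5-dihydrofuran, which is the [1,3]-O-shift isomer of an aryl oxirane (O3, C2, C1) carrying the vinyl unit C5=C4H2 on C1; after the shift the bicyclic alkene is C2-symmetric.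
Forward: the ring C5–C6–O7–C8–C1 is made first (etherification, then Heck closure), the arylidene on C1 is epoxidised, the spiro oxirane is expanded to the second oxolane ring, and water is added across C1=C5 last.
Stereochemistry: C6 comes from the chiral iridium catalyst; C2 from reagent-controlled epoxidation and is kept through the ring expansion because the C2–O3 bond is never broken; C1 and C5 come from syn hydroboration on the face opposite both aryl groups, where the C2 axis makes both regiochemical outcomes the same compound.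

Key step: step 7

Remark: the SMILES is read as ring-fusion OH and H cis to each other and both aryl groups on the opposite face (both endo); the route is built for exactly this diastereomer and enantiomer.

Step 1
Reactants: 1 (E)-3-(3,4-dimethoxyphenyl)prop-2-enal
Product: 3 (Z)-2-bromo-3-(3,4-dimethoxyphenyl)prop-2-enal, via dibromo aldehyde 2 (not isolated)
Conditions: Br2 (1.05 equiv), CH2Cl2, −20 °C; then Et3N, 0 °C to rt
Reagents that add atoms: bromine, BrBr
Why: Anti addition of Br2 to the enal C=C followed by base-induced elimination of HBr from the α-CH (bromination–dehydrobromination of an enal) should give the (Z)-α-bromo enal, addition to the alkene being faster than ring bromination at low temperature.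

Step 2
Reactants: 3 (Z)-2-bromo-3-(3,4-dimethoxyphenyl)prop-2-enal
Product: 4 (Z)-2-bromo-3-(3,4-dimethoxyphenyl)prop-2-en-1-ol
Conditions: NaBH4, MeOH, 0 °C
Reagents that add atoms: none
Why: Borohydride 1,2-reduction of the aldehyde should leave the vinyl bromide and the alkene geometry untouched.

Step 3
Reactants: 5 (E)-3-(3,4-dimethoxyphenyl)prop-2-en-1-ol
Product: 6 (E)-3-(3,4-dimethoxyphenyl)prop-2-en-1-yl methyl carbonate
Conditions: ClCO2Me, pyridine, CH2Cl2, 0 °C
Reagents that add atoms: methyl chloroformate, COC(=O)Cl
Why: O-Acylation of the primary allylic alcohol with a chloroformate installs the carbonate leaving group needed for π-allyl formation.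

Step 4
Reactants: 4 (Z)-2-bromo-3-(3,4-dimethoxyphenyl)prop-2-en-1-ol; 6 (E)-3-(3,4-dimethoxyphenyl)prop-2-en-1-yl methyl carbonate
Product: 7 4-[(1S)-1-{[(2Z)-2-bromo-3-(3,4-dimethoxyphenyl)prop-2-en-1-yl]oxy}prop-2-en-1-yl]-1,2-dimethoxybenzene
Conditions: 4, LiN(SiMe3)2, THF, 0 °C; CuI; then 6, [Ir(cod)Cl]2 (2 mol %), (Sa,S,S)-O,O'-(1,1'-binaphthyl-2,2'-diyl) N,N-bis(1-phenylethyl)phosphoramidite (4 mol %), THF, rt
Reagents that add atoms: none
Why: Iridium-catalysed asymmetric allylic etherification with a copper alkoxide: the iridium–phosphoramidite catalyst ionises 6 to a π-allyl complex that the alkoxide of 4 attacks at the aryl-bearing terminus, so the branched ether should form with its stereocentre (the later C6) set (S) by the ligand antipode chosen for that sense, while the vinyl bromide is inert to this catalyst.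

Step 5
Reactants: 7 4-[(1S)-1-{[(2Z)-2-bromo-3-(3,4-dimethoxyphenyl)prop-2-en-1-yl]oxy}prop-2-en-1-yl]-1,2-dimethoxybenzene
Product: 8 (2R)-2-(3,4-dimethoxyphenyl)-4-[(E)-(3,4-dimethoxyphenyl)methylidene]-3-methylideneoxolane
Conditions: Pd(OAc)2 (5 mol %), PPh3 (12 mol %), Ag2CO3, MeCN, 60 °C, dark
Reagents that add atoms: none
Why: Intramolecular Heck reaction of a 2-bromo-1,6-diene: oxidative addition of zerovalent palladium into the vinyl C–Br bond, 5-exo-trig carbopalladation of the terminal vinyl group with retention of the bromoalkene geometry, and β-hydride elimination of the only β-hydrogen should give the exocyclic 1,3-diene, with Ag2CO3 taking up HBr and suppressing hydride re-addition; the existing stereocentre is not touched (its descriptor changes from S to R only through the priority rules).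

Step 6
Reactants: 8 (2R)-2-(3,4-dimethoxyphenyl)-4-[(E)-(3,4-dimethoxyphenyl)methylidene]-3-methylideneoxolane
Product: 9 (2R,3R,6R)-2,6-bis(3,4-dimethoxyphenyl)-7-methylidene-1,5-dioxaspiro[2.4]heptane
Conditions: D-fructose-derived Shi ketone (30 mol %), KHSO5 (as 2KHSO5·KHSO4·K2SO4), K2CO3, Bu4NHSO4, MeCN–CH2(OMe)2 / aq. Na2B4O7 buffer, 0 °C
Reagents that add atoms: potassium peroxymonosulfate, [K+].[O-]S(=O)(=O)OO
Why: Shi asymmetric epoxidation by the chiral dioxirane should pick the electron-rich trisubstituted arylidene over the 1,1-disubstituted methylene and, by stereospecific syn oxygen transfer under reagent control, set the benzylic oxirane carbon (R) and the spiro carbon (R), the oxygen arriving on the ring face opposite the C6 aryl group so that reagent and substrate are matched, while the buffered basic medium protects the acid-labile aryl oxirane.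

Step 7
Reactants: 9 (2R,3R,6R)-2,6-bis(3,4-dimethoxyphenyl)-7-methylidene-1,5-dioxaspiro[2.4]heptane
Product: 10 (2R,6R)-2,6-bis(3,4-dimethoxyphenyl)-3,7-dioxabicyclo[3.3.0]oct-1(5)-ene
Conditions: Cu(hfacac)2 (copper bis(hexafluoroacetylacetonate), 5 mol %), toluene, 80–110 °C
Reagents that add atoms: none
Why: Copper-catalysed ring expansion of a vinyl oxirane to a 2,5-dihydrofuran (formal [1,3]-O shift): the Lewis-acidic divalent copper centre binds the oxirane oxygen, the tertiary allylic spiro C–O bond ionises to a copper alkoxide/allyl cation pair (or the σ-allyl copper species proposed for this catalyst), and the alkoxide recloses at the CH2 terminus. The closest known reaction is the Cu(hfacac)2-catalysed rearrangement of 2-aryl-3-vinyl oxiranes to 2-aryl-2,5-dihydrofurans, which keeps the configuration of the aryl-bearing carbon because its C–O bond is never broken. The new five-membered ring is closed by O–C bond formation, the benzylic alkoxide oxygen attacking the exocyclic methylene carbon of the allyl unit (an SN1'-like 5-endo closure, open to a cationic terminus), and the existing oxolane ring holds the alkoxide arm and the methylene cis on the new C=C so that only this ring can form. No new stereocentre is created: the benzylic (R) centre is carried through unchanged, the spiro centre is deleted, and the product becomes C2-symmetric with both aryl groups on one face. The selectivity needed is cleavage of the spiro allylic C–O bond and not the benzylic one (which would give 1,2-shift carbonyl products or epimerisation); it should be secured by the tertiary allylic nature of the spiro carbon, by relief of spiro strain and by the mild, non-protic catalyst.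

Step 8
Reactants: 10 (2R,6R)-2,6-bis(3,4-dimethoxyphenyl)-3,7-dioxabicyclo[3.3.0]oct-1(5)-ene
Product: 12 (1R,2R,5S,6S)-2,6-bis(3,4-dimethoxyphenyl)-3,7-dioxabicyclo[3.3.0]octan-1-ol, via alkylborane 11 (not isolated)
Conditions: BH3·THF, THF, 0 °C to rt; then NaOH, H2O2, 0 °C to rt
Reagents that add atoms: borane (as BH3·THF; its boron is carried by 11 only), B; hydrogen peroxide, OO
Why: Hydroboration–oxidation: BH3 should add H and B syn across the strained tetrasubstituted C1=C5 bond from the face opposite both aryl groups, the C2 axis of 10 makes boron at C1 or at C5 the same compound, and oxidation with retention gives the tertiary alcohol with cis ring fusion and both aryl groups endo.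

**Compound list**
1 | (E)-3-(3,4-dimethoxyphenyl)prop-2-enal | COc1ccc(/C=C/C=O)cc1OC | starting material
2 | rel-(2R,3S)-2,3-dibromo-3-(3,4-dimethoxyphenyl)propanal (racemic anti adduct) | O=C[C@@H](Br)[C@@H](Br)c1ccc(OC)c(OC)c1 | intermediate
3 | (Z)-2-bromo-3-(3,4-dimethoxyphenyl)prop-2-enal | COc1ccc(/C=C(\Br)C=O)cc1OC | intermediate
4 | (Z)-2-bromo-3-(3,4-dimethoxyphenyl)prop-2-en-1-ol | COc1ccc(/C=C(\Br)CO)cc1OC | intermediate
5 | (E)-3-(3,4-dimethoxyphenyl)prop-2-en-1-ol | COc1ccc(/C=C/CO)cc1OC | starting material
6 | (E)-3-(3,4-dimethoxyphenyl)prop-2-en-1-yl methyl carbonate | COC(=O)OC/C=C/c1ccc(OC)c(OC)c1 | intermediate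
7 | 4-[(1S)-1-{[(2Z)-2-bromo-3-(3,4-dimethoxyphenyl)prop-2-en-1-yl]oxy}prop-2-en-1-yl]-1,2-dimethoxybenzene | C=C[C@@H](c1ccc(OC)c(OC)c1)OC/C(Br)=C/c1ccc(OC)c(OC)c1 | intermediate
8 | (2R)-2-(3,4-dimethoxyphenyl)-4-[(E)-(3,4-dimethoxyphenyl)methylidene]-3-methylideneoxolane | C=C1[C@@H](c2ccc(OC)c(OC)c2)OC/C1=C/c1ccc(OC)c(OC)c1 | intermediate
9 | (2R,3R,6R)-2,6-bis(3,4-dimethoxyphenyl)-7-methylidene-1,5-dioxaspiro[2.4]heptane | C=C1[C@@H](c2ccc(OC)c(OC)c2)OC[C@]12O[C@@H]2c1ccc(OC)c(OC)c1 | intermediate
10 | (2R,6R)-2,6-bis(3,4-dimethoxyphenyl)-3,7-dioxabicyclo[3.3.0]oct-1(5)-ene | COc1ccc(cc1OC)[C@H]1OCC2=C1CO[C@@H]2c1ccc(OC)c(OC)c1 | intermediate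
11 | [(1S,2S,5S,6S)-2,6-bis(3,4-dimethoxyphenyl)-3,7-dioxabicyclo[3.3.0]octan-1-yl]borane | COc1ccc([C@H]2OC[C@@]3(B)[C@@H](c4ccc(OC)c(OC)c4)OC[C@@H]23)cc1OC | intermediate
12 | (1R,2R,5S,6S)-2,6-bis(3,4-dimethoxyphenyl)-3,7-dioxabicyclo[3.3.0]octan-1-ol | COc1ccc([C@H]2OC[C@@]3(O)[C@@H](c4ccc(OC)c(OC)c4)OC[C@@H]23)cc1OC | target

Total step count: 8. Longest linear sequence: 7 steps (1 → 3 → 4 → 7 → 8 → 9 → 10 → 12).

**Steps most likely to fail**

Step 7. What may go wrong is ionisation of the benzylic oxirane C–O bond of the electron-rich aryl oxirane, followed by 1,2-shift to carbonyl compounds, or Lewis-acid ionisation of the allylic benzylic ether with loss of configuration at C6. The fallback sets out from 9 and comes back at 10. The oxirane is opened in SN2' fashion by iodide at the exocyclic methylene (LiI, AcOH, THF, 0 °C), which should give the allylic iodide (R)-(3,4-dimethoxyphenyl)[(5R)-5-(3,4-dimethoxyphenyl)-4-(iodomethyl)-2,5-dihydrofuran-3-yl]methanol F1 without touching the benzylic C–O bond. K2CO3 in MeCN should then close the second ring by 5-exo-tet O-alkylation to give 10.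

Step 5. What may go wrong is re-addition of palladium hydride to the strained exocyclic diene (its aryl group points to the inside), which moves the double bonds into the aromatic furan or scrambles the arylidene geometry. The fallback sets out from 6 and comes back at 10. Sonogashira coupling of 4-iodo-1,2-dimethoxybenzene with prop-2-yn-1-ol (PdCl2(PPh3)2, CuI, Et3N) should give 3-(3,4-dimethoxyphenyl)prop-2-yn-1-ol F2. Etherification of F2 with 6 under the conditions of step 4 should give the enyne 4-[(1S)-1-{[3-(3,4-dimethoxyphenyl)prop-2-yn-1-yl]oxy}prop-2-en-1-yl]-1,2-dimethoxybenzene F3. Palladium-catalysed enyne cycloisomerisation (Pd(OAc)2, PPh3, benzene, 60 °C) should then give the unstrained diene (2R)-2-(3,4-dimethoxyphenyl)-4-[(Z)-(3,4-dimethoxyphenyl)methylidene]-3-methylideneoxolane F4 with the aryl group on the outside. Epoxidation of F4 with the same D-fructose-derived ketone should again make the benzylic carbon (R), now with the oxygen syn to the C6 aryl group under reagent control, to give (2R,3S,6R)-2,6-bis(3,4-dimethoxyphenyl)-7-methylidene-1,5-dioxaspiro[2.4]heptane F5. Cu(hfacac)2 as in step 7 should convert F5 into 10, because only the benzylic centre survives the ring expansion.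

Step 6. What may go wrong is incomplete site selection between the two alkenes of the diene, or acid-promoted opening of the electron-rich aryl oxirane during isolation. The fallback sets out from 8 and comes back at 10, and it replaces steps 6 and 7 by a six-to-five ring contraction. [4+2] Cycloaddition of singlet oxygen (O2, tetraphenylporphyrin, hν, CH2Cl2, −78 °C) to the s-cis diene, on the face opposite the aryl group of the oxolane, should give the endoperoxide (2R,7R)-2,7-bis(3,4-dimethoxyphenyl)-3,4,8-trioxabicyclo[4.3.0]non-1(6)-ene F6; the inside aryl group turns to the face away from the oxygen. PPh3 should then attack the peroxide oxygen on the CH2 group, and the benzylic alkoxide displaces Ph3P=O at that CH2 (5-exo-tet) to give 10 with the benzylic C–O bond intact.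

**Further compounds**
F1 | step 7 | (R)-(3,4-dimethoxyphenyl)[(5R)-5-(3,4-dimethoxyphenyl)-4-(iodomethyl)-2,5-dihydrofuran-3-yl]methanol | ICC1=C(CO[C@@H]1c2ccc(OC)c(OC)c2)[C@H](O)c1ccc(OC)c(OC)c1
F2 | step 5 | 3-(3,4-dimethoxyphenyl)prop-2-yn-1-ol | COc1ccc(C#CCO)cc1OC
F3 | step 5 | 4-[(1S)-1-{[3-(3,4-dimethoxyphenyl)prop-2-yn-1-yl]oxy}prop-2-en-1-yl]-1,2-dimethoxybenzene | C=C[C@@H](c1ccc(OC)c(OC)c1)OCC#Cc1ccc(OC)c(OC)c1
F4 | step 5 | (2R)-2-(3,4-dimethoxyphenyl)-4-[(Z)-(3,4-dimethoxyphenyl)methylidene]-3-methylideneoxolane | C=C1[C@@H](c2ccc(OC)c(OC)c2)OC/C1=C\c1ccc(OC)c(OC)c1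
F5 | step 5 | (2R,3S,6R)-2,6-bis(3,4-dimethoxyphenyl)-7-methylidene-1,5-dioxaspiro[2.4]heptane | C=C1[C@@H](c2ccc(OC)c(OC)c2)OC[C@@]12O[C@@H]2c1ccc(OC)c(OC)c1
F6 | step 6 | (2R,7R)-2,7-bis(3,4-dimethoxyphenyl)-3,4,8-trioxabicyclo[4.3.0]non-1(6)-ene | COc1ccc(cc1OC)[C@H]1OCC2=C1COO[C@@H]2c1ccc(OC)c(OC)c1
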